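Time first: after 1.04 d the west run reads 0.6% starting material, and its product readings stay near 68.2% through 6.00 d. So compare the height of that plateau from run to run.

| setting | west | south | north-west | Tuesday's | Thursday's | Sunday's | Monday's | Friday's |
|---|---|---|---|---|---|---|---|---|
| starting material | 0.11 M | 0.055 M | 0.083 M | 0.11 M | 0.11 M (in portions, 3, over 8.0 d) | 0.11 M | 0.11 M | 0.11 M (fed, over 8.0 d) |
| reagent | 2.5 equiv | 2.5 equiv | 2.5 equiv | 2.50 equiv (fed, over 8.0 d) | 2.50 equiv | 2.50 equiv (fed, over 20 h) | 2.50 equiv | 2.50 equiv |
| remark | run made earlier | run made earlier | run made earlier | all else is in the flask from the start; the feed brings no volume worth counting | first portion at the start, last at 8.0 d | all else is in the flask from the start; the feed brings no volume worth counting | everything together at the start | all else is in the flask from the start; the feed brings no volume worth counting |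
| time |  |  |  | 10 d | 10 d | 10 d | 10 d | 10 d |

| run | time / d | product / % | starting material / % |
|---|---|---|---|
| west | 1.04 | 67.3 | 0.6 |
| west | 2.08 | 69.2 | 0 |
| west | 3.00 | 68.2 | 0.6 |
| west | 4.00 | 67.2 | 1.2 |
| west | 5.00 | 68.5 | 1.5 |
| west | 6.00 | 68.6 | 0 |
| south | 1.25 | 81.2 | 0.5 |
| south | 2.50 | 80.7 | 0.4 |
| south | 4.00 | 80.4 | 0.5 |
| south | 5.00 | 80.9 | 0.3 |
| south | 6.00 | 80.9 | 0 |
| south | 8.00 | 81.2 | 0.5 |
| north-west | 0.500 | 63.8 | 14.4 |
| north-west | 1.67 | 73.6 | 0.7 |
| north-west | 3.00 | 73.3 | 0 |
| north-west | 4.00 | 74.6 | 0.4 |
| north-west | 6.00 | 73.9 | 0 |
| north-west | 8.00 | 74.1 | 0.6 |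

(standard deviation of a reading: 0.5 percentage points)

- which flask leads in amount of product, in percent of the starting material charged ("all alike" within 1.5 percentage points) (Tuesday's / Thursday's / Sunday's / Monday's / Friday's / all alike)
- how much product is there at the end, in percent of the starting material charged: Tuesday's
- how much product is there at the end, in percent of the starting material charged: Thursday's
- how much product is there at the end, in percent of the starting material charged: Sunday's
- how much product is there at the end, in percent of the starting material charged: Monday's
- how much product is there at the end, in percent of the starting material charged: Friday's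



The plateau rises on dilution, to 73.9% in the north-west run and 80.9% in the south run. In the north-west run, product reads 74.5% of the starting material consumed at 0.500 d, against the plateau of 73.9%, although starting material reads 14.4% there and 0.7% at 1.67 d. So the loss does not appear to follow c(starting material), and you can try c(reagent), charged at 2.5 equiv.

Let starting material form product with first-order constant k and be lost at k·g·c(reagent), so that product yield is Y = 1/(1 + g·c(reagent)). Here g is the selectivity factor, loss per product formed per unit c(reagent). With c(reagent) taken as the charge, the runs give 1.70 M⁻¹, 1.70 M⁻¹ and 1.72 M⁻¹, so take 1.71 M⁻¹. The north-west reading at 0.500 d gives a total decay constant of 3.88 d⁻¹. Dividing by 1 + g·c(reagent) leaves 2.86 d⁻¹, a life of 0.349 d.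

With the reagent in the flask from the start, as in Monday's, Thursday's and Friday's, take c(reagent) as the charge again, and this reckoning gives Y as 68.1%; at that held c(reagent), dosing starting material leaves the ratio of its two losses unchanged.

Feeding reagent at rate r is solved from the slow end. Starting material is in the flask from the start while c(reagent) grows as r·t, so as an estimate it meets about r times its life, and that life shortens by 1 + x, where x = g·c(reagent) met. So x(1 + x) = b, with feed number b = g·r/k. For Tuesday's, r is 0.0344 M d⁻¹, b is 0.0205, x is 0.0201, and Y is 98.0%. For Sunday's, b is 0.197 and x is 0.168, so Y is 85.6%. The c(reagent) reckoned as met in Sunday's, 0.0982 M, is still below the charge.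

The forecast puts Tuesday's first, with Tuesday's 97%, Thursday's 68.5%, Sunday's 87%, Monday's 68% and Friday's 68.5%, on the ground “Feeding reagent keeps it low while starting material is consumed”; for Sunday's it stands higher than this reckoning.

The simulation puts Tuesday's first, with Tuesday's 98.1%, Thursday's 69.3%, Sunday's 87.1%, Monday's 68.6% and Friday's 69.4%.

    intermediate B ⇌ intermediate D (K = 0.377, k = 0.0955 h⁻¹)
    reagent + intermediate A ⇌ intermediate C (K = 0.566 M⁻¹, k = 0.0919 M⁻¹ h⁻¹)
    intermediate C ⇌ intermediate E (K = 8.30, k = 0.967 h⁻¹)
    starting material + reagent → intermediate A (k = 0.223 M⁻¹ h⁻¹)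
    starting material → product (k = 0.123 h⁻¹)
    reagent + intermediate A → intermediate B (k = 0.137 M⁻¹ h⁻¹)

Now take Tuesday's with 10.0 equiv of reagent, all else held. The feed rises to 0.138 M d⁻¹, so with the same g and k the feed number is 0.0820, larger than Tuesday's. Then x is 0.0762, and the reckoning gives 92.9%. The simulated neighbour holds 4.51% intermediate B, 1.69% intermediate D and 93.4% product.

All runs were computed for an exercise, and the scatter is random.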